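The route rests on disconnecting the bond between coumarin C8 and the ring CH beside the quaternary carbon. The key step exploits two features: in the cyclohexene ring this CH ends the allylic triad CH–CH=C(CH3), and in the benzopyranone ring C8 is ortho to the C7 oxygen, which marks the bond as the outcome of an aromatic Claisen shift. In one operation, palladium-catalysed O-allylation of 7-hydroxycoumarin by a Diels–Alder-derived allylic acetate (its oxygen on the carbon that later bears C8, cis to vinyl) and in situ [3,3] rearrangement of the tertiary 7-O-cyclohexenyl ether join the fragments, forge the C8–C bond and set its stereocentre by 1,3-chirality transfer. O-Methylation and a closing Heck reaction complete the dimer.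

Key step: step 4

Assumption: the (R)-configured oxazaborolidinium catalyst is taken to deliver the (1R,2S) adduct in step 2; should the sense of induction be the opposite, its enantiomer is used.

Step 1
Reactants: 1 3-methylbut-2-enal
Product: 2 (E)-3-methylbuta-1,3-dien-1-yl acetate
Conditions: isopropenyl acetate, p-TsOH·H2O (cat.), hydroquinone (trace), 95 °C, acetone distilled off; fractional distillation
Reagents that add atoms: isopropenyl acetate, CC(=C)OC(C)=O
Why: Acid-catalysed enol ester exchange through the vinylogous enol of the enal should give the dienyl acetate, the E isomer being favoured under these equilibrating conditions because the Z isomer suffers allylic strain against the isopropenyl unit.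

Step 2
Reactants: 2 (E)-3-methylbuta-1,3-dien-1-yl acetate and 3 2-methylprop-2-enal (methacrolein)
Product: 4 (1R,2S)-2-acetoxy-1,4-dimethylcyclohex-3-ene-1-carbaldehyde (acetoxy and formyl cis)
Conditions: (R)-B-o-tolyl diphenylprolinol-derived oxazaborolidine protonated by HNTf2 (15 mol %), CH2Cl2, −78 → −40 °C
Reagents that add atoms: none
Why: In this enantioselective Diels–Alder reaction catalysed by a chiral oxazaborolidinium ion, the acetoxy and methyl groups of the diene both direct the quaternary carbon next to the acetoxy-bearing carbon and para to the ring methyl, the formyl group reacts endo so that acetate and formyl end up cis, and the catalyst shields one face of the bound enal to fix the absolute configuration of both new stereocentres.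

Step 3
Reactants: 4 (1R,2S)-2-acetoxy-1,4-dimethylcyclohex-3-ene-1-carbaldehyde
Product: 5 (1S,6S)-6-ethenyl-3,6-dimethylcyclohex-2-en-1-yl acetate (acetoxy and vinyl cis)
Conditions: Ph3PCH3Br, KN(SiMe3)2, THF, 0 °C; then 4, −78 → 0 °C
Reagents that add atoms: methyltriphenylphosphonium bromide, C[P+](c1ccccc1)(c1ccccc1)c1ccccc1.[Br-]
Why: Wittig methylenation of the non-enolisable aldehyde should be much faster than attack of the ylide on the acetate, and no stereocentre is touched (the descriptor of the quaternary carbon changes from R to S only because vinyl ranks below the acetoxy-bearing ring carbon).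

Step 4
Reactants: 5 (1S,6S)-6-ethenyl-3,6-dimethylcyclohex-2-en-1-yl acetate and 6 7-hydroxy-2H-chromen-2-one (7-hydroxycoumarin)
Product: 9 8-[(1S,6S)-6-ethenyl-3,6-dimethylcyclohex-2-en-1-yl]-7-hydroxy-2H-chromen-2-one, via tertiary aryl ether 7 (not isolated), via dienone 8 (not isolated)
Conditions: Pd(PPh3)4 (5 mol %), Cs2CO3 (1.1 equiv), 1,4-dioxane, 60 °C; then 130 °C (sealed vessel); aq. HCl work-up
Reagents that add atoms: none
Why: Zerovalent palladium ionises the acetate of 5 with inversion to a π-allyl complex that spans the acetoxy carbon, the ring CH= and the methyl-bearing carbon, and the cesium phenoxide of 6 attacks the face opposite the metal, so the ether oxygen of 7 sits on the face the acetate occupied, cis to the vinyl group (double inversion, Tsuji–Trost etherification); any ether formed at the secondary terminus is re-ionised by the catalyst and drains into 7. On heating, 7 undergoes the aromatic Claisen rearrangement, a concerted suprafacial [3,3] shift through a boat-like six-membered transition state that forms the C8–CH bond next to the quaternary carbon and moves the ring double bond to the methyl-bearing carbon, and dienone 8 then enolises to phenol 9. The closest known reactions are the palladium-catalysed O-allylation of phenols and the thermal rearrangement of 7-(1,1-dimethylallyloxy)coumarin to the 8-prenyl phenol osthenol. No ring is closed in this step. The new stereocentre is controlled by 1,3-chirality transfer: the endo Diels–Alder placed the acetate cis to the future vinyl group, palladium hands this face to the tertiary C–O bond, and the sigmatropic shift delivers C8 to the same face. The step needs C8 rather than C6, secured by the higher double-bond character of the C7–C8 bond of the benzopyranone, and rearrangement of the tertiary rather than the secondary ether, secured by the much lower barrier of tertiary allyl aryl ethers under the equilibrating catalyst.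

Step 5
Reactants: 9 8-[(1S,6S)-6-ethenyl-3,6-dimethylcyclohex-2-en-1-yl]-7-hydroxy-2H-chromen-2-one
Product: 10 8-[(1S,6S)-6-ethenyl-3,6-dimethylcyclohex-2-en-1-yl]-7-methoxy-2H-chromen-2-one
Conditions: MeI, K2CO3, acetone, 50 °C
Reagents that add atoms: iodomethane, CI
Why: Williamson O-methylation of the phenoxide should proceed cleanly, since the lactone, the alkenes and both stereocentres are inert to K2CO3 in acetone.

Step 6
Reactants: 6 7-hydroxy-2H-chromen-2-one
Product: 11 7-hydroxy-8-iodo-2H-chromen-2-one
Conditions: I2, KI, 20% aq. NH3, 0 °C → rt; then aq. HCl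
Reagents that add atoms: iodine, II
Why: Electrophilic aromatic iodination of the phenoxide should occur at C8, the ortho position flanked by the phenoxide and the ring oxygen and the most nucleophilic site of 7-hydroxycoumarin.

Step 7
Reactants: 11 7-hydroxy-8-iodo-2H-chromen-2-one
Product: 12 8-iodo-7-methoxy-2H-chromen-2-one
Conditions: MeI, K2CO3, acetone, 50 °C
Reagents that add atoms: iodomethane, CI
Why: Williamson O-methylation of the acidic iodophenol should be straightforward and leaves the aryl iodide untouched.

Step 8
Reactants: 10 8-[(1S,6S)-6-ethenyl-3,6-dimethylcyclohex-2-en-1-yl]-7-methoxy-2H-chromen-2-one and 12 8-iodo-7-methoxy-2H-chromen-2-one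
Product: 13 7-methoxy-8-[(1S,6S)-6-[(E)-2-(7-methoxy-2-oxo-2H-chromen-8-yl)ethenyl]-3,6-dimethylcyclohex-2-en-1-yl]-2H-chromen-2-one (CNP0156435.2)
Conditions: Pd(OAc)2 (10 mol %), Bu4NCl, NaHCO3, DMF, 90 °C
Reagents that add atoms: none
Why: In this Mizoroki–Heck reaction, oxidative addition of the aryl iodide, insertion at the terminal carbon of the only monosubstituted alkene and syn β-hydride elimination, possible only from the benzylic CH2 because the neighbouring carbon is quaternary, should give the E-styrene without touching the trisubstituted ring alkene, the coumarin double bonds or the stereocentres.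

Compound list
1 | 3-methylbut-2-enal | CC(C)=CC=O | starting material
2 | (E)-3-methylbuta-1,3-dien-1-yl acetate | CC(=C)/C=C/OC(C)=O | intermediate
3 | 2-methylprop-2-enal | CC(=C)C=O | starting material
4 | (1R,2S)-2-acetoxy-1,4-dimethylcyclohex-3-ene-1-carbaldehyde | O=C[C@]1(C)CCC(C)=C[C@@H]1OC(C)=O | intermediate
5 | (1S,6S)-6-ethenyl-3,6-dimethylcyclohex-2-en-1-yl acetate | C=C[C@]1(C)CCC(C)=C[C@@H]1OC(C)=O | intermediate
6 | 7-hydroxy-2H-chromen-2-one | Oc1ccc2ccc(=O)oc2c1 | starting material
7 | 7-{[(1S,4S)-4-ethenyl-1,4-dimethylcyclohex-2-en-1-yl]oxy}-2H-chromen-2-one (tertiary aryl ether, oxygen cis to vinyl; not isolated) | C=C[C@]1(C)CC[C@](C)(Oc2ccc3ccc(=O)oc3c2)C=C1 | intermediate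
8 | 8-[(1R,6S)-6-ethenyl-3,6-dimethylcyclohex-2-en-1-yl]-8H-chromene-2,7-dione (Claisen dienone; configuration at the transient sp3 carbon C8 left open, lost on enolisation; not isolated) | C=C[C@]1(C)CCC(C)=C[C@@H]1C1C(=O)C=CC2=C1OC(=O)C=C2 | intermediate
9 | 8-[(1S,6S)-6-ethenyl-3,6-dimethylcyclohex-2-en-1-yl]-7-hydroxy-2H-chromen-2-one | C=C[C@]1(C)CCC(C)=C[C@@H]1c1c(O)ccc2ccc(=O)oc12 | intermediate
10 | 8-[(1S,6S)-6-ethenyl-3,6-dimethylcyclohex-2-en-1-yl]-7-methoxy-2H-chromen-2-one | C=C[C@]1(C)CCC(C)=C[C@@H]1c1c(OC)ccc2ccc(=O)oc12 | intermediate
11 | 7-hydroxy-8-iodo-2H-chromen-2-one | Oc1ccc2ccc(=O)oc2c1I | intermediate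
12 | 8-iodo-7-methoxy-2H-chromen-2-one | COc1ccc2ccc(=O)oc2c1I | intermediate
13 | 7-methoxy-8-[(1S,6S)-6-[(E)-2-(7-methoxy-2-oxo-2H-chromen-8-yl)ethenyl]-3,6-dimethylcyclohex-2-en-1-yl]-2H-chromen-2-one | COc1ccc2ccc(=O)oc2c1/C=C/[C@]1(C)CCC(C)=C[C@@H]1c1c(OC)ccc2ccc(=O)oc12 | target

Total step count: 8. Longest linear sequence: 6 steps (steps 1, 2, 3, 4, 5 and 8); steps 6 and 7 prepare the aryl iodide.

Steps most likely to fail

Step 4. The phenoxide may be captured mainly at the secondary terminus, and that ether may rearrange into the methyl-bearing carbon instead of draining into 7. The π-allyl intermediate may lose a β-hydrogen to give a diene, and metal exchange on the π-allyl face may erode the stereochemical relay. The fallback sets out from 5 and comes back at 9. Methanolysis of 5 (K2CO3 cat., MeOH) should give (1S,6S)-6-ethenyl-3,6-dimethylcyclohex-2-en-1-ol F1. F1 and 6 would then be joined by Friedel–Crafts allylation (BF3·OEt2, CH2Cl2/1,4-dioxane, −10 °C): the allyl cation should be captured by C8 at its secondary terminus, as in acid-mediated couplings of menthadienol with resorcinols. The configuration of the new centre would then rest on substrate bias alone, so the epimers (and any C6 isomer) would be separated before the route is rejoined at 9.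

Step 2. The strong Lewis acid may polymerise the acyloxydiene, or facial discrimination at the α-branched enal may be insufficient. The fallback sets out from 2 and 3 and comes back at 5. Cycloaddition promoted by BF3·OEt2 (CH2Cl2, −78 °C) should give the racemic cis adduct, (1R,2S)/(1S,2R)-2-acetoxy-1,4-dimethylcyclohex-3-ene-1-carbaldehyde F2. Wittig methylenation as in step 3 should give racemic cis-6-ethenyl-3,6-dimethylcyclohex-2-en-1-yl acetate F3. Kinetic resolution by lipase-mediated hydrolysis (Burkholderia cepacia lipase, phosphate buffer pH 7/MTBE, rt) is expected, by the empirical rule for secondary carbinols, to cleave the (1R,6R)-acetate to (1R,6R)-6-ethenyl-3,6-dimethylcyclohex-2-en-1-ol F4 and to leave the (1S,6S)-acetate 5, which is separated by chromatography.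

Step 8. Insertion of the doubly ortho-substituted arylpalladium species into the vinyl group on the quaternary carbon may be slow, so that reductive loss of iodine from 12 outpaces coupling. The fallback sets out from 12 and comes back at 13. Suzuki–Miyaura vinylation of 12 with potassium vinyltrifluoroborate (PdCl2(dppf), Cs2CO3, THF/H2O, 70 °C) should give 8-ethenyl-7-methoxy-2H-chromen-2-one F5. Cross-metathesis of F5 (in excess) with 10 (second-generation Hoveyda–Grubbs catalyst, CH2Cl2, 40 °C) should give the E-alkene 13 with loss of ethylene, the hindered vinyl group of 10 being unable to homodimerise.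

Further compounds
F1 | step 4 | (1S,6S)-6-ethenyl-3,6-dimethylcyclohex-2-en-1-ol | C=C[C@]1(C)CCC(C)=C[C@@H]1O
F2 | step 2 | racemic cis-2-acetoxy-1,4-dimethylcyclohex-3-ene-1-carbaldehyde, (1R,2S) and (1S,2R) | O=C[C@]1(C)CCC(C)=C[C@@H]1OC(C)=O.O=C[C@@]1(C)CCC(C)=C[C@H]1OC(C)=O
F3 | step 2 | racemic cis-6-ethenyl-3,6-dimethylcyclohex-2-en-1-yl acetate, (1S,6S) and (1R,6R) | C=C[C@]1(C)CCC(C)=C[C@@H]1OC(C)=O.C=C[C@@]1(C)CCC(C)=C[C@H]1OC(C)=O
F4 | step 2 | (1R,6R)-6-ethenyl-3,6-dimethylcyclohex-2-en-1-ol | C=C[C@@]1(C)CCC(C)=C[C@H]1O
F5 | step 8 | 8-ethenyl-7-methoxy-2H-chromen-2-one | C=Cc1c(OC)ccc2ccc(=O)oc12
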